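Atoms carry abietane numbers: ring B is C5–C10 (C5 bears the isopropenyl group, C10 the methyl group and the propanoate chain C1–C3, C7 the ketone); ring C is C8, C9, C11–C14.
The design rests on the oxygen pattern of ring C: C12 and C14 carry oxygen on either side of the isopropyl-bearing C13, so the ring is a latent resorcinol that opens on paper to a β,δ-triketone with carbonyls at C9, C14 and C12. The retrosynthesis first removes the C11 and C7 oxygens, then cuts C9–C11 (aldol aromatisation), C8–C14 (aldol addition), C10–C1 (Michael addition) and C5–C4 (conjugate addition).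
Forward: ring B is built first from 2-methylcyclohex-2-en-1-one, isopropenylmagnesium bromide and methyl acrylate; the chain C14–C13(i-Pr)–C12–C11 is attached to C8 and oxidised to the triketone; ring C then closes as the resorcinol; C7 and finally C11 are oxidised.
Stereochemistry: C5 is set by a CuBr·SMe2-catalysed conjugate addition steered by a chiral ferrocenyl diphosphine; C10 is set by attack of the acrylate anti to the C5 isopropenyl group, reinforced by an (S)-1-phenylethylamine imine; neither centre can epimerise afterwards.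

Key step: step 8

Remark: the facial sense of the catalyst formed from CuBr·SMe2 and the diphosphine (step 1) and of the (S)-1-phenylethylamine imine (step 2) is assumed to follow the parent alkyl Grignard and 2-methylcyclohexanone cases; if step 1 should deliver the 3S ketone, the antipodal ligand is used.

Step 1
Reactants: 1 2-methylcyclohex-2-en-1-one; 2 isopropenylmagnesium bromide
Product: 4 (3R)-2-methyl-3-(prop-1-en-2-yl)cyclohexan-1-one (C2 epimers), via bromomagnesium enolate 3 (not isolated)
Conditions: CuBr·SMe2 (5 mol %), Taniaphos-type ferrocenyl diphosphine (6 mol %), t-BuOMe, −78 °C; aq. NH4Cl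
Reagents that add atoms: none
Why: Copper-catalysed asymmetric conjugate addition of a Grignard reagent to an α-substituted cyclic enone, in which the chiral catalyst formed from CuBr·SMe2 and the diphosphine should deliver the isopropenyl group to one enantiotopic face of the β-carbon (3R, the future C5), while protonation of the enolate leaves C2 as an inconsequential epimer mixture.

Step 2
Reactants: 4 (3R)-2-methyl-3-(prop-1-en-2-yl)cyclohexan-1-one; 5 methyl acrylate
Product: 8 methyl 3-[(1S,2S)-1-methyl-6-oxo-2-(prop-1-en-2-yl)cyclohexyl]propanoate (ring B keto ester), via ketimine 6 (not isolated), via alkylated ketimine 7 (not isolated)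
Conditions: (S)-1-phenylethylamine, TsOH (cat.), toluene, reflux (−H2O); methyl acrylate (1.5 equiv), THF, 40 °C; 10% aq. AcOH, rt
Reagents that add atoms: none
Why: Michael addition of a chiral ketimine through its more substituted secondary enamine tautomer (aza-ene-like transition state), so the acrylate should enter only at the methyl-bearing carbon, anti to the neighbouring isopropenyl group and on the face favoured by the (S)-auxiliary (matched pair), which sets the quaternary centre (future C10) as S.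

Step 3
Reactants: 9 ethyl 2-acetyl-3-methylbutanoate (ethyl 2-isopropylacetoacetate)
Product: 10 ethyl 3-hydroxy-2-(propan-2-yl)butanoate (racemic diastereomer mixture)
Conditions: NaBH4, EtOH, 0 °C
Reagents that add atoms: none
Why: Chemoselective borohydride reduction of the ketone of a β-keto ester; both stereocentres become sp2 carbons later, so the mixture is used as such.

Step 4
Reactants: 10 ethyl 3-hydroxy-2-(propan-2-yl)butanoate
Product: 11 ethyl 2-(propan-2-yl)-3-(triethylsilyloxy)butanoate
Conditions: Et3SiCl, imidazole, CH2Cl2, 0 °C → rt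
Reagents that add atoms: triethylsilyl chloride, CC[Si](Cl)(CC)CC
Why: Standard silylation of a secondary alcohol; the triethylsilyl ether should survive hydride reduction and the enolate aldol but be cleaved by dilute acid.

Step 5
Reactants: 11 ethyl 2-(propan-2-yl)-3-(triethylsilyloxy)butanoate
Product: 12 2-(propan-2-yl)-3-(triethylsilyloxy)butanal
Conditions: i-Bu2AlH (1.05 equiv), CH2Cl2, −78 °C; aq. KNaC4H4O6
Reagents that add atoms: none
Why: Partial reduction of an ester with i-Bu2AlH, in which the α-branched tetrahedral aluminium hemiacetal should persist at −78 °C and release the aldehyde only on work-up.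

Step 6
Reactants: 8 methyl 3-[(1S,2S)-1-methyl-6-oxo-2-(prop-1-en-2-yl)cyclohexyl]propanoate; 12 2-(propan-2-yl)-3-(triethylsilyloxy)butanal
Product: 15 methyl 3-[(1S,2S)-5-[1,3-dihydroxy-2-(propan-2-yl)butyl]-1-methyl-6-oxo-2-(prop-1-en-2-yl)cyclohexyl]propanoate (diastereomer mixture), via lithium enolate 13 (not isolated), via silyl-protected aldol 14 (not isolated)
Conditions: LiN(i-Pr)2 (1.05 equiv), THF, −78 °C; 12; then 1 M HCl, THF, 0 °C → rt
Reagents that add atoms: none
Why: Directed aldol addition of a kinetic lithium enolate, which can form only at C8 because C10 is quaternary and the ketone is far more acidic than the ester, joins C8 to C14, and the acidic work-up removes the triethylsilyl group; the new stereocentres are erased in steps 7 and 8.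

Step 7
Reactants: 15 methyl 3-[(1S,2S)-5-[1,3-dihydroxy-2-(propan-2-yl)butyl]-1-methyl-6-oxo-2-(prop-1-en-2-yl)cyclohexyl]propanoate
Product: 16 methyl 3-[(1S,2S)-1-methyl-6-oxo-5-[3-oxo-2-(propan-2-yl)butanoyl]-2-(prop-1-en-2-yl)cyclohexyl]propanoate (triketone, enol tautomers)
Conditions: Dess–Martin periodinane (3 equiv), pyridine, CH2Cl2, 0 °C → rt; used without chromatography
Reagents that add atoms: none
Why: Dess–Martin oxidation of both secondary alcohols under buffered conditions should give the 1,3,5-triketone without the acid that would dehydrate it to a 4-pyranone.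

Step 8
Reactants: 16 methyl 3-[(1S,2S)-1-methyl-6-oxo-5-[3-oxo-2-(propan-2-yl)butanoyl]-2-(prop-1-en-2-yl)cyclohexyl]propanoate
Product: 18 methyl 3-[(1S,2S)-5,7-dihydroxy-1-methyl-6-(propan-2-yl)-2-(prop-1-en-2-yl)-1,2,3,4-tetrahydronaphthalen-1-yl]propanoate (resorcinol with OH at C12 and C14), via ring C aldol adduct 17 (not isolated)
Conditions: NaOMe (4 equiv), degassed MeOH, Ar, rt → 60 °C; then 1 M HCl
Reagents that add atoms: none
Why: Sodium methoxide deprotonates the tricarbonyl chain at several sites in equilibrium, and the enolate of the terminal acetyl group (C11) adds to the ring B carbonyl C9 to give the β-hydroxy ketone 17, which eliminates water and tautomerises twice to the benzene-1,3-diol, the thermodynamic sink. The nearest precedent is the classical base-induced conversion of heptane-2,4,6-trione-type triketones into orcinol-type resorcinols, the flask version of the way folded polyketide chains become aromatic. Ring C forms by a 6-(enolendo)-exo-trig aldol closure, and no other carbon–carbon closure of this chain gives an unstrained six-membered ring, the alternatives being four-membered or bridged. No stereocentre arises, and the two present ones cannot epimerise because C10 is quaternary and C5 has no carbonyl neighbour. The step needs cyclisation through carbon and not through oxygen, which the basic medium should secure (acid would lead to the 4-pyranone), and methoxide in methanol cannot change the methyl ester. Attack at C9 beside the quaternary C10 is hindered, but the reaction is intramolecular and pulled forward by aromatisation, as in Robinson-type closures onto ketones flanked by quaternary carbons.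

Step 9
Reactants: 18 methyl 3-[(1S,2S)-5,7-dihydroxy-1-methyl-6-(propan-2-yl)-2-(prop-1-en-2-yl)-1,2,3,4-tetrahydronaphthalen-1-yl]propanoate
Product: 19 methyl 3-[(1S,2S)-5,7-bis(methoxymethoxy)-1-methyl-6-(propan-2-yl)-2-(prop-1-en-2-yl)-1,2,3,4-tetrahydronaphthalen-1-yl]propanoate
Conditions: NaH (2.5 equiv), MeOCH2Cl (2.5 equiv), DMF, 0 °C → rt
Reagents that add atoms: chloromethyl methyl ether, COCCl
Why: Williamson-type O-alkylation of both phenoxides blocks quinone-methide chemistry and leaves an electron-rich bis-ether suited to hydride abstraction at C7.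

Step 10
Reactants: 19 methyl 3-[(1S,2S)-5,7-bis(methoxymethoxy)-1-methyl-6-(propan-2-yl)-2-(prop-1-en-2-yl)-1,2,3,4-tetrahydronaphthalen-1-yl]propanoate
Product: 21 methyl 3-[(1S,2S)-5,7-bis(methoxymethoxy)-1-methyl-4-oxo-6-(propan-2-yl)-2-(prop-1-en-2-yl)-1,2,3,4-tetrahydronaphthalen-1-yl]propanoate, via C7 alcohol 20 (not isolated)
Conditions: DDQ (2.5 equiv), 1,4-dioxane–H2O (10:1), rt
Reagents that add atoms: water, O
Why: DDQ benzylic oxidation, in which hydride abstraction at C7 gives a cation stabilised by the para C12 and ortho C14 oxygens, water adds and a second equivalent oxidises the alcohol to the aryl ketone, while the isopropyl methine is twisted out of conjugation between two ortho substituents and the allylic C5–H is not activated.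

Step 11
Reactants: 21 methyl 3-[(1S,2S)-5,7-bis(methoxymethoxy)-1-methyl-4-oxo-6-(propan-2-yl)-2-(prop-1-en-2-yl)-1,2,3,4-tetrahydronaphthalen-1-yl]propanoate
Product: 22 methyl 3-[(1S,2S)-5,7-dihydroxy-1-methyl-4-oxo-6-(propan-2-yl)-2-(prop-1-en-2-yl)-1,2,3,4-tetrahydronaphthalen-1-yl]propanoate
Conditions: HCl (cat.), MeOH, 40 °C
Reagents that add atoms: none
Why: Acid-catalysed transacetalisation of the aryl methoxymethyl ethers to methanol, under which the methyl ester is inert and brief mild acid should leave the isopropenyl group intact.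

Step 12
Reactants: 22 methyl 3-[(1S,2S)-5,7-dihydroxy-1-methyl-4-oxo-6-(propan-2-yl)-2-(prop-1-en-2-yl)-1,2,3,4-tetrahydronaphthalen-1-yl]propanoate
Product: 23 methyl 3-[(1S,2S)-7-hydroxy-1-methyl-4,5,8-trioxo-6-(propan-2-yl)-2-(prop-1-en-2-yl)-1,2,3,4,5,8-hexahydronaphthalen-1-yl]propanoate (CNP0308749.1)
Conditions: K2[ON(SO3)2] (2.5 equiv), KH2PO4 buffer, acetone–H2O, rt
Reagents that add atoms: potassium nitrosodisulfonate (Fremy's salt), [K+].[K+].[O]N(S(=O)(=O)[O-])S(=O)(=O)[O-]
Why: Teuber oxidation, in which the nitroxide abstracts a phenolic hydrogen, a second equivalent couples at C11 (the only unsubstituted ring carbon) and loss of imidodisulfonate gives the quinone; whichever hydroxyl is oxidised, tautomerisation should lead to the same 12-hydroxy-11,14-quinone.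

Compound list
1 | 2-methylcyclohex-2-en-1-one | CC1=CCCCC1=O | starting material
2 | isopropenylmagnesium bromide | C=C(C)[Mg]Br | starting material
3 | bromomagnesium enolate of 4 (bromomagnesium 2-methyl-3-(prop-1-en-2-yl)cyclohex-1-en-1-olate, same configuration at the isopropenyl carbon) | C=C(C)[C@@H]1CCCC(O[Mg]Br)=C1C | intermediate
4 | (3R)-2-methyl-3-(prop-1-en-2-yl)cyclohexan-1-one (C2 epimers) | C=C(C)[C@@H]1CCCC(=O)C1C | intermediate
5 | methyl acrylate | C=CC(=O)OC | starting material
6 | (3R)-2-methyl-N-[(1S)-1-phenylethyl]-3-(prop-1-en-2-yl)cyclohexan-1-imine | C=C(C)[C@@H]1CCCC(=N[C@@H](C)c2ccccc2)C1C | intermediate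
7 | methyl 3-[(1S,2S)-1-methyl-6-{[(1S)-1-phenylethyl]imino}-2-(prop-1-en-2-yl)cyclohexyl]propanoate | C=C(C)[C@@H]1CCCC(=N[C@@H](C)c2ccccc2)[C@@]1(C)CCC(=O)OC | intermediate
8 | methyl 3-[(1S,2S)-1-methyl-6-oxo-2-(prop-1-en-2-yl)cyclohexyl]propanoate | C=C(C)[C@@H]1CCCC(=O)[C@@]1(C)CCC(=O)OC | intermediate
9 | ethyl 2-acetyl-3-methylbutanoate (ethyl 2-isopropylacetoacetate) | CCOC(=O)C(C(C)C)C(C)=O | starting material
10 | ethyl 3-hydroxy-2-(propan-2-yl)butanoate | CCOC(=O)C(C(C)C)C(C)O | intermediate
11 | ethyl 2-(propan-2-yl)-3-(triethylsilyloxy)butanoate | CCOC(=O)C(C(C)C)C(C)O[Si](CC)(CC)CC | intermediate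
12 | 2-(propan-2-yl)-3-(triethylsilyloxy)butanal | O=CC(C(C)C)C(C)O[Si](CC)(CC)CC | intermediate
13 | lithium enolate of 8 (C8=C9 enolate) | C=C(C)[C@@H]1CCC=C(O[Li])[C@@]1(C)CCC(=O)OC | intermediate
14 | methyl 3-[(1S,2S)-5-[1-hydroxy-2-(propan-2-yl)-3-(triethylsilyloxy)butyl]-1-methyl-6-oxo-2-(prop-1-en-2-yl)cyclohexyl]propanoate | C=C(C)[C@@H]1CCC(C(O)C(C(C)C)C(C)O[Si](CC)(CC)CC)C(=O)[C@@]1(C)CCC(=O)OC | intermediate
15 | methyl 3-[(1S,2S)-5-[1,3-dihydroxy-2-(propan-2-yl)butyl]-1-methyl-6-oxo-2-(prop-1-en-2-yl)cyclohexyl]propanoate | C=C(C)[C@@H]1CCC(C(O)C(C(C)C)C(C)O)C(=O)[C@@]1(C)CCC(=O)OC | intermediate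
16 | methyl 3-[(1S,2S)-1-methyl-6-oxo-5-[3-oxo-2-(propan-2-yl)butanoyl]-2-(prop-1-en-2-yl)cyclohexyl]propanoate | C=C(C)[C@@H]1CCC(C(=O)C(C(C)C)C(C)=O)C(=O)[C@@]1(C)CCC(=O)OC | intermediate
17 | methyl 3-[(1S,2S)-8a-hydroxy-1-methyl-5,7-dioxo-6-(propan-2-yl)-2-(prop-1-en-2-yl)decahydronaphthalen-1-yl]propanoate | C=C(C)[C@@H]1CCC2C(=O)C(C(C)C)C(=O)CC2(O)[C@@]1(C)CCC(=O)OC | intermediate
18 | methyl 3-[(1S,2S)-5,7-dihydroxy-1-methyl-6-(propan-2-yl)-2-(prop-1-en-2-yl)-1,2,3,4-tetrahydronaphthalen-1-yl]propanoate | C=C(C)[C@@H]1CCc2c(O)c(C(C)C)c(O)cc2[C@@]1(C)CCC(=O)OC | intermediate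
19 | methyl 3-[(1S,2S)-5,7-bis(methoxymethoxy)-1-methyl-6-(propan-2-yl)-2-(prop-1-en-2-yl)-1,2,3,4-tetrahydronaphthalen-1-yl]propanoate | C=C(C)[C@@H]1CCc2c(OCOC)c(C(C)C)c(OCOC)cc2[C@@]1(C)CCC(=O)OC | intermediate
20 | methyl 3-[(1S,2S)-4-hydroxy-5,7-bis(methoxymethoxy)-1-methyl-6-(propan-2-yl)-2-(prop-1-en-2-yl)-1,2,3,4-tetrahydronaphthalen-1-yl]propanoate | C=C(C)[C@@H]1CC(O)c2c(OCOC)c(C(C)C)c(OCOC)cc2[C@@]1(C)CCC(=O)OC | intermediate
21 | methyl 3-[(1S,2S)-5,7-bis(methoxymethoxy)-1-methyl-4-oxo-6-(propan-2-yl)-2-(prop-1-en-2-yl)-1,2,3,4-tetrahydronaphthalen-1-yl]propanoate | C=C(C)[C@@H]1CC(=O)c2c(OCOC)c(C(C)C)c(OCOC)cc2[C@@]1(C)CCC(=O)OC | intermediate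
22 | methyl 3-[(1S,2S)-5,7-dihydroxy-1-methyl-4-oxo-6-(propan-2-yl)-2-(prop-1-en-2-yl)-1,2,3,4-tetrahydronaphthalen-1-yl]propanoate | C=C(C)[C@@H]1CC(=O)c2c(O)c(C(C)C)c(O)cc2[C@@]1(C)CCC(=O)OC | intermediate
23 | methyl 3-[(1S,2S)-7-hydroxy-1-methyl-4,5,8-trioxo-6-(propan-2-yl)-2-(prop-1-en-2-yl)-1,2,3,4,5,8-hexahydronaphthalen-1-yl]propanoate (CNP0308749.1) | C=C(C)[C@@H]1CC(=O)C2=C(C(=O)C(O)=C(C(C)C)C2=O)[C@@]1(C)CCC(=O)OC | target

Total step count: 12.
Longest linear sequence: 10 steps (9 → 23 through steps 3–12); 9 steps from 1.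

Steps most likely to fail

1. Step 8. The carbon–carbon closure at the enolised, hindered C9 carbonyl may be slow, so that closure through oxygen (dehydration to the 4-pyranone) or methoxide-induced retro-Claisen cleavage of the β-diketone takes over. Fallback: lower the oxidation level at C14, so that C9 is a plain ketone and a single kinetic enolate does the closure. It sets out from 14, isolated by leaving out the acid treatment of step 6. The C14 hydroxyl is silylated (t-BuMe2SiOTf, 2,6-lutidine) to the bis-silyl ether F1. The more labile triethylsilyl group is removed (PPTS, MeOH) to give alcohol F2, and Dess–Martin oxidation gives methyl ketone F3. KN(SiMe3)2 in THF at −78 °C forms the kinetic C11 enolate, which adds to C9 in the same six-membered aldol mode to give the ring C carbinol F4. HF·pyridine frees the C14 alcohol (diol F5), and Dess–Martin oxidation of this secondary alcohol gives 17, which loses water and enolises to 18 with a trace of acid or base. The route is rejoined at 17 and thus at 18.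

2. Step 1. Transfer of an alkenyl rather than an alkyl group from magnesium through copper may proceed with poor enantioface discrimination and with some 1,2-addition. Fallback: give up catalytic induction and resolve. From 1 and 2 with CuBr·SMe2 alone the racemic ketone F6 is made. KOt-Bu-catalysed Michael addition to 5 in t-BuOH gives the racemic keto ester F7, the acrylate again entering at the methyl-bearing carbon anti to the isopropenyl group. F7 is separated by preparative chromatography on a chiral stationary phase; its (1S,2S) enantiomer is 8, where the route is rejoined.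

3. Step 12. Hydrogen abstraction from a phenol deactivated by the conjugated C7 ketone and by chelation of the C14 hydroxyl may be sluggish, so that decomposition or over-oxidation competes. Fallback: bring in the C11 oxygen while ring C is still electron-rich. It sets out from 18: K2[ON(SO3)2] gives the hydroxyquinone F8, and Na2S2O4 reduces it to the triol F9, which is protected at once (NaH, MeOCH2Cl, DMF) as the tris(methoxymethyl) ether F10. DDQ in wet dioxane oxidises C7 as in step 10 to ketone F11. HCl in MeOH removes the three ethers, and the resulting triol F12 is oxidised by air during work-up to 23, where the route ends.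

Further compounds
F1 | step 8 | methyl 3-[(1S,2S)-5-[1-(tert-butyldimethylsilyloxy)-2-(propan-2-yl)-3-(triethylsilyloxy)butyl]-1-methyl-6-oxo-2-(prop-1-en-2-yl)cyclohexyl]propanoate | C=C(C)[C@@H]1CCC(C(O[Si](C)(C)C(C)(C)C)C(C(C)C)C(C)O[Si](CC)(CC)CC)C(=O)[C@@]1(C)CCC(=O)OC
F2 | step 8 | methyl 3-[(1S,2S)-5-[1-(tert-butyldimethylsilyloxy)-3-hydroxy-2-(propan-2-yl)butyl]-1-methyl-6-oxo-2-(prop-1-en-2-yl)cyclohexyl]propanoate | C=C(C)[C@@H]1CCC(C(O[Si](C)(C)C(C)(C)C)C(C(C)C)C(C)O)C(=O)[C@@]1(C)CCC(=O)OC
F3 | step 8 | methyl 3-[(1S,2S)-5-[1-(tert-butyldimethylsilyloxy)-3-oxo-2-(propan-2-yl)butyl]-1-methyl-6-oxo-2-(prop-1-en-2-yl)cyclohexyl]propanoate | C=C(C)[C@@H]1CCC(C(O[Si](C)(C)C(C)(C)C)C(C(C)C)C(C)=O)C(=O)[C@@]1(C)CCC(=O)OC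
F4 | step 8 | methyl 3-[(1S,2S)-5-(tert-butyldimethylsilyloxy)-8a-hydroxy-1-methyl-7-oxo-6-(propan-2-yl)-2-(prop-1-en-2-yl)decahydronaphthalen-1-yl]propanoate | C=C(C)[C@@H]1CCC2C(O[Si](C)(C)C(C)(C)C)C(C(C)C)C(=O)CC2(O)[C@@]1(C)CCC(=O)OC
F5 | step 8 | methyl 3-[(1S,2S)-5,8a-dihydroxy-1-methyl-7-oxo-6-(propan-2-yl)-2-(prop-1-en-2-yl)decahydronaphthalen-1-yl]propanoate | C=C(C)[C@@H]1CCC2C(O)C(C(C)C)C(=O)CC2(O)[C@@]1(C)CCC(=O)OC
F6 | step 1 | racemic 2-methyl-3-(prop-1-en-2-yl)cyclohexan-1-one | C=C(C)[C@@H]1CCCC(=O)C1C.C=C(C)[C@H]1CCCC(=O)C1C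
F7 | step 1 | racemic methyl 3-[(1S*,2S*)-1-methyl-6-oxo-2-(prop-1-en-2-yl)cyclohexyl]propanoate | C=C(C)[C@@H]1CCCC(=O)[C@@]1(C)CCC(=O)OC.C=C(C)[C@H]1CCCC(=O)[C@]1(C)CCC(=O)OC
F8 | step 12 | methyl 3-[(1S,2S)-7-hydroxy-1-methyl-5,8-dioxo-6-(propan-2-yl)-2-(prop-1-en-2-yl)-1,2,3,4,5,8-hexahydronaphthalen-1-yl]propanoate | C=C(C)[C@@H]1CCC2=C(C(=O)C(O)=C(C(C)C)C2=O)[C@@]1(C)CCC(=O)OC
F9 | step 12 | methyl 3-[(1S,2S)-5,7,8-trihydroxy-1-methyl-6-(propan-2-yl)-2-(prop-1-en-2-yl)-1,2,3,4-tetrahydronaphthalen-1-yl]propanoate | C=C(C)[C@@H]1CCc2c(O)c(C(C)C)c(O)c(O)c2[C@@]1(C)CCC(=O)OC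
F10 | step 12 | methyl 3-[(1S,2S)-5,7,8-tris(methoxymethoxy)-1-methyl-6-(propan-2-yl)-2-(prop-1-en-2-yl)-1,2,3,4-tetrahydronaphthalen-1-yl]propanoate | C=C(C)[C@@H]1CCc2c(OCOC)c(C(C)C)c(OCOC)c(OCOC)c2[C@@]1(C)CCC(=O)OC
F11 | step 12 | methyl 3-[(1S,2S)-5,7,8-tris(methoxymethoxy)-1-methyl-4-oxo-6-(propan-2-yl)-2-(prop-1-en-2-yl)-1,2,3,4-tetrahydronaphthalen-1-yl]propanoate | C=C(C)[C@@H]1CC(=O)c2c(OCOC)c(C(C)C)c(OCOC)c(OCOC)c2[C@@]1(C)CCC(=O)OC
F12 | step 12 | methyl 3-[(1S,2S)-5,7,8-trihydroxy-1-methyl-4-oxo-6-(propan-2-yl)-2-(prop-1-en-2-yl)-1,2,3,4-tetrahydronaphthalen-1-yl]propanoate | C=C(C)[C@@H]1CC(=O)c2c(O)c(C(C)C)c(O)c(O)c2[C@@]1(C)CCC(=O)OC
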